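**Plan**

- Retrosynthesis: the target is read as lutein 3-O-palmitate. The cuts are, in order: the ester C–O bond at C3 (palmitoyl chloride), the C3–O and C3'–O bonds (back to (6'R)-α-carotene), the ring bonds C1–C6 and C1'–C6' (back to acyclic lycopene), then C11=C12, C11'=C12' and C9–C10 (C10 dialdehyde, pseudoionone, vinyl Grignard reagent).
- Forward: the C40 chain is joined first by a C15 + C10 + C15 double Wittig reaction. Ring ε (C1'–C6') is then closed by lycopene ε-cyclase and ring β (C1–C6) by lycopene β-cyclase in one pot. The two hydroxyls follow by enzymatic C–H oxidation, and the palmitate comes last.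
- Enabling feature: ring β (C1–C6, C5=C6) and ring ε (C1'–C6', C4'=C5') are both what a Me2C=CH–CH2–CH2–C(Me)=CH ψ-end becomes after protonation at C2, C1–C6 bond formation and loss of H6 or H4'. Lycopene carries two such ends, no ring and no stereocenter.
- Stereochemistry: C6' (R) comes from the ε-cyclase, C3 (R) from one P450 hydroxylase and C3' (R) from a second. The all-E chain comes from E-configured building blocks and thermal equilibration. The last step touches no stereocenter, and C3' is deliberately not taken through a ketone, which would leave its configuration to substrate control.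

Key step: step 4

Assumption: the SMILES corresponds to (3R,3'R,6'R)-β,ε-carotene-3,3'-diol acylated at the ring β hydroxyl; the recombinant cyclases, hydroxylases and their redox partner proteins are treated as catalysts obtained by standard expression in Escherichia coli and are not counted as compounds or steps.

**Route**

Step 1
Reactants: 1 pseudoionone, (3E,5E)-6,10-dimethylundeca-3,5,9-trien-2-one (E,E-enriched grade); 2 vinylmagnesium bromide
Product: 3 vinyl-ψ-ionol, (4E,6E)-3,7,11-trimethyldodeca-1,4,6,10-tetraen-3-ol (racemic at C3)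
Conditions: 2 (1.2 equiv, 1 M in THF), THF, −20 → 0 °C; sat. aq. NH4Cl
Reagents that add atoms: none
Why: Grignard 1,2-addition of the hard vinyl nucleophile to the ketone carbonyl of the dienone at low temperature, where conjugate addition should not compete; the tertiary carbinol centre forms racemic and is erased in step 2.

Step 2
Reactants: 3 vinyl-ψ-ionol
Product: 4 [(2E,4E,6E)-3,7,11-trimethyldodeca-2,4,6,10-tetraen-1-yl]triphenylphosphonium bromide
Conditions: PPh3·HBr (1.05 equiv), MeOH, 0 °C → rt; crystallization from EtOAc
Reagents that add atoms: triphenylphosphine hydrobromide, [Br-].c1ccc(cc1)[PH+](c1ccccc1)c1ccccc1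
Why: SN1-type allylic substitution with transposition, in which acid ionizes the tertiary doubly allylic alcohol to a delocalized cation that PPh3 captures at the unhindered primary terminus, giving the conjugated trienyl Wittig salt mainly as the 2E isomer.

Step 3
Reactants: 4 C15 phosphonium bromide (2.2 equiv); 5 C10 dialdehyde, (2E,4E,6E)-2,7-dimethylocta-2,4,6-trienedial
Product: 8 all-E-lycopene, via ylide 6 (not isolated), via apo-12'-lycopenal 7 (not isolated)
Conditions: NaOMe (2.3 equiv), MeOH/CH2Cl2, 0 °C → rt, dark, N2; then heptane, reflux; crystallization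
Reagents that add atoms: none
Why: Double Wittig olefination of the symmetrical dialdehyde with the semi-stabilized allylic ylide forms C11=C12 and C11'=C12', and the E/Z mixture at these bonds is equilibrated thermally to the all-E isomer, which crystallizes and leaves Z isomers (including any 5Z material from the pseudoionone) in the mother liquor.

Step 4
Reactants: 8 all-E-lycopene
Product: 10 (6'R)-α-carotene, via δ-carotene 9 (not isolated)
Conditions: 8 in phosphatidylcholine liposomes, Tris-HCl pH 7.8, a recombinant lycopene ε-cyclase (chosen by screening to close a single end and give 6'R; E. coli membrane fraction), FAD, NADPH (cat.), N2, 30 °C, dark, until 8 is consumed; then recombinant lycopene β-cyclase (CrtY of Pantoea ananatis), 30 °C; CHCl3/MeOH extraction, chromatography on deactivated Al2O3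
Reagents that add atoms: none
Why: Each cyclase is a flavoprotein that needs reduced FAD but causes no net redox change and acts as an enzyme-bound Brønsted acid: it protonates C2' (ε-cyclase) or C2 (β-cyclase) of a terminal Me2C=CH unit, the tertiary C1'/C1 cation is captured by the C5'=C6' or C5=C6 double bond to form the C1'–C6' or C1–C6 bond, and the resulting tertiary C5'/C5 cation is quenched by loss of H4' (ring ε, C4'=C5') or H6 (ring β, C5=C6). The closest known reaction type is the acid-initiated cation–olefin cyclization, here in its native enzymatic form, which has been reproduced with recombinant cyclases in Escherichia coli and in membrane or liposome assays. Both rings are six-membered carbocycles closed in the 6-endo mode with respect to the attacking C5=C6 alkene through a chair-like fold of C1 to C6. The only new stereocenter, C6', is set by the chosen ε-cyclase, whose active site fixes the fold of the ψ-end and therefore the face of C6' that bonds to C1' and the removal of H4', which should give 6'R; ring β has no stereocenter because H6 is lost. The step needs exactly one ring ε and one ring β: the ε-cyclase must close only one end of lycopene and is allowed to consume 8 completely before the β-cyclase, which accepts the remaining ψ-end of 9, is added, so that β,β-carotene should not form.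

Step 5
Reactants: 10 (6'R)-α-carotene
Product: 12 (3R,3'R,6'R)-lutein, via zeinoxanthin 11 (not isolated)
Conditions: 10 in Tween 80/phosphatidylcholine micelles, KH2PO4/K2HPO4 buffer pH 7.4, a recombinant P450 hydroxylase (taken from a screening panel for 3R selectivity), ferredoxin, ferredoxin–NADP+ reductase, NADPH (cat.), D-glucose, glucose dehydrogenase, air, 28 °C, dark; then a second recombinant P450 hydroxylase (screened likewise for 3'R), same cofactor system; EtOAc extraction, chromatography on SiO2
Reagents that add atoms: dioxygen, O=O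
Why: Cytochrome P450 monooxygenation (hydrogen abstraction and oxygen rebound with retention): the first enzyme hydroxylates C3 of ring β to give 11 with the 3R configuration and the second then hydroxylates the allylic C3' of ring ε on the face trans to the C6' side chain (3'R), each configuration being fixed by the single prochiral C–H bond that the active site presents to the high-valent oxoiron haem.

Step 6
Reactants: 12 (3R,3'R,6'R)-lutein; 13 palmitoyl chloride
Product: 14 lutein 3-O-palmitate, (3R,3'R,6'R)-3'-hydroxy-β,ε-caroten-3-yl hexadecanoate (target)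
Conditions: 13 (1.0 equiv, slow addition), pyridine, THF, −30 → 0 °C, dark, Ar; chromatography on SiO2, recovered 12 recycled
Reagents that add atoms: none
Why: Einhorn-type O-acylation (acid chloride, pyridine) under kinetic control, in which the equatorial, non-allylic C3 hydroxyl of ring β should react ahead of the C3' hydroxyl of ring ε, which is expected to be pseudoaxial and syn to an axial C1' methyl group; pyridine buffers the HCl so that the allylic C3'–O bond is not ionized and no stereocenter is touched.

**Compound list**

1 | pseudoionone, (3E,5E)-6,10-dimethylundeca-3,5,9-trien-2-one | CC(C)=CCC/C(C)=C/C=C/C(C)=O | starting material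
2 | vinylmagnesium bromide | C=C[Mg]Br | starting material
3 | vinyl-ψ-ionol, (4E,6E)-3,7,11-trimethyldodeca-1,4,6,10-tetraen-3-ol, racemic at C3 | CC(C)=CCC/C(C)=C/C=C/C(C)(O)C=C | intermediate
4 | [(2E,4E,6E)-3,7,11-trimethyldodeca-2,4,6,10-tetraen-1-yl]triphenylphosphonium bromide | CC(C)=CCC/C(C)=C/C=C/C(C)=C/C[P+](c1ccccc1)(c1ccccc1)c1ccccc1.[Br-] | intermediate
5 | C10 dialdehyde, (2E,4E,6E)-2,7-dimethylocta-2,4,6-trienedial | O=C/C(C)=C/C=C/C=C(C)/C=O | starting material
6 | ylide, [(2E,4E,6E)-3,7,11-trimethyldodeca-2,4,6,10-tetraenylidene]triphenylphosphorane, formed in the flask | CC(C)=CCC/C(C)=C/C=C/C(C)=C/C=P(c1ccccc1)(c1ccccc1)c1ccccc1 | intermediate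
7 | apo-12'-lycopenal, all-E-12'-apo-ψ-caroten-12'-al (C25 aldehyde of the first olefination), formed in the flask | CC(C)=CCC/C(C)=C/C=C/C(C)=C/C=C/C(C)=C/C=C/C=C(C)/C=O | intermediate
8 | all-E-lycopene, ψ,ψ-carotene | CC(C)=CCC/C(C)=C/C=C/C(C)=C/C=C/C(C)=C/C=C/C=C(C)/C=C/C=C(C)/C=C/C=C(C)/CCC=C(C)C | intermediate
9 | δ-carotene, (6R)-ε,ψ-carotene, formed in the flask | CC(C)=CCC/C(C)=C/C=C/C(C)=C/C=C/C(C)=C/C=C/C=C(C)/C=C/C=C(C)/C=C/[C@H]1C(C)=CCCC1(C)C | intermediate
10 | (6'R)-α-carotene, (6'R)-β,ε-carotene | CC1=C(/C=C/C(C)=C/C=C/C(C)=C/C=C/C=C(C)/C=C/C=C(C)/C=C/[C@H]2C(C)=CCCC2(C)C)C(C)(C)CCC1 | intermediate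
11 | zeinoxanthin, (3R,6'R)-β,ε-caroten-3-ol, formed in the flask | O[C@@H]1CC(C)=C(/C=C/C(C)=C/C=C/C(C)=C/C=C/C=C(C)/C=C/C=C(C)/C=C/[C@H]2C(C)=CCCC2(C)C)C(C)(C)C1 | intermediate
12 | lutein, (3R,3'R,6'R)-β,ε-carotene-3,3'-diol | O[C@@H]1CC(C)=C(/C=C/C(C)=C/C=C/C(C)=C/C=C/C=C(C)/C=C/C=C(C)/C=C/[C@H]2C(C)=C[C@H](O)CC2(C)C)C(C)(C)C1 | intermediate
13 | palmitoyl chloride, hexadecanoyl chloride | CCCCCCCCCCCCCCCC(=O)Cl | starting material
14 | lutein 3-O-palmitate, (3R,3'R,6'R)-3'-hydroxy-β,ε-caroten-3-yl hexadecanoate | CCCCCCCCCCCCCCCC(=O)O[C@@H]1CC(C)=C(/C=C/C(C)=C/C=C/C(C)=C/C=C/C=C(C)/C=C/C=C(C)/C=C/[C@H]2C(C)=C[C@H](O)CC2(C)C)C(C)(C)C1 | target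

**Step count and risks**

Total step count: 6. Longest linear sequence: 6 steps (1 → 3 → 4 → 8 → 10 → 12 → 14).

Steps most likely to fail:

1. Step 5 (hydroxylation).
 - What may go wrong: slow or stalled oxygen transfer, because two monooxygenases with a three-protein electron chain must turn over a water-insoluble C40 hydrocarbon held in micelles. The reaction may stop after the first hydroxylation, and the polyene may bleach oxidatively during a long aerobic incubation.
 - Fallback: it sets out from C10 dialdehyde 5 and comes back at lutein 12. The oxygen atoms are brought in with the end groups and the chain is joined by two Wittig reactions, so neither step 4 nor step 5 is needed.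
 - Dialdehyde 5, in excess, would be condensed (NaOMe, MeOH/CH2Cl2) with [(2E,4E)-5-[(4R)-4-hydroxy-2,6,6-trimethylcyclohex-1-en-1-yl]-3-methylpenta-2,4-dien-1-yl]triphenylphosphonium chloride F1, to give (3R)-3-hydroxy-12'-apo-β-caroten-12'-al F2.
 - A second Wittig reaction of F2 with [(2E,4E)-5-[(1R,4R)-4-hydroxy-2,6,6-trimethylcyclohex-2-en-1-yl]-3-methylpenta-2,4-dien-1-yl]triphenylphosphonium chloride F3, followed by thermal E/Z equilibration and crystallization, would give 12, which re-enters at step 6.
 - F1 and F3 are known hydroxylated C15 building blocks; each would be prepared separately from the corresponding enantiopure 3-hydroxyionone, which would then be the source of all three stereocenters.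

2. Step 4 (cyclization).
 - What may go wrong: incomplete or unbalanced cyclization. Aggregated lycopene may be delivered poorly to the membrane-bound cyclases, the ε-cyclase may stop before every molecule carries one ring ε, and any lycopene left when the β-cyclase is added is diverted to ring β at both ends.
 - Fallback: it sets out from C10 dialdehyde 5 and comes back at (6'R)-α-carotene 10. The two end groups are bought as ionones and the C6' stereocenter is taken from (R)-α-ionone.
 - Dialdehyde 5, in excess, would be condensed (NaOMe, MeOH/CH2Cl2) with one equivalent of commercial [(2E,4E)-3-methyl-5-(2,6,6-trimethylcyclohex-1-en-1-yl)penta-2,4-dien-1-yl]triphenylphosphonium bromide to give 12'-apo-β-caroten-12'-al F4.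
 - Commercial (R)-α-ionone would be taken through the operations of steps 1 and 2: addition of 2 gives (1E)-3-methyl-1-[(1R)-2,6,6-trimethylcyclohex-2-en-1-yl]penta-1,4-dien-3-ol F5, and PPh3·HBr converts it into [(2E,4E)-3-methyl-5-[(1R)-2,6,6-trimethylcyclohex-2-en-1-yl]penta-2,4-dien-1-yl]triphenylphosphonium bromide F6.
 - A Wittig reaction of F4 with F6, thermal equilibration and crystallization would give 10, which re-enters at step 5.

3. Step 6 (acylation).
 - What may go wrong: insufficient discrimination between the two secondary hydroxyls, so that acylation at C3' and double acylation compete, or ionization of the allylic C3'–O bond by adventitious acid.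
 - Fallback: it sets out from lutein 12 and comes back at target 14. The two hydroxyls are made chemically different before the acyl group is introduced.
 - Activated MnO2 (CH2Cl2, rt, dark) should oxidize only the allylic C3' hydroxyl and give (3R,6'R)-3-hydroxy-β,ε-caroten-3'-one F7.
 - The single remaining hydroxyl would be acylated with 13 and pyridine to give (3R,6'R)-3'-oxo-β,ε-caroten-3-yl hexadecanoate F8.
 - Luche reduction (NaBH4, CeCl3·7H2O, MeOH/THF, −40 °C) would return the allylic alcohol as 14 together with its C3' epimer, (3R,3'S,6'R)-3'-hydroxy-β,ε-caroten-3-yl hexadecanoate F9.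
 - 14 would be separated by chromatography, and F9 re-oxidized with MnO2 to F8 and recycled.
 - This detour fixes the position of the ester beyond doubt but leaves the C3' configuration to substrate control of a hydride addition, which is why it is not the main path.

**Further compounds**

F1 | step 5 | [(2E,4E)-5-[(4R)-4-hydroxy-2,6,6-trimethylcyclohex-1-en-1-yl]-3-methylpenta-2,4-dien-1-yl]triphenylphosphonium chloride | [Cl-].O[C@@H]1CC(C)=C(/C=C/C(C)=C/C[P+](c2ccccc2)(c2ccccc2)c2ccccc2)C(C)(C)C1
F2 | step 5 | (3R)-3-hydroxy-12'-apo-β-caroten-12'-al | O[C@@H]1CC(C)=C(/C=C/C(C)=C/C=C/C(C)=C/C=C/C=C(C)/C=O)C(C)(C)C1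
F3 | step 5 | [(2E,4E)-5-[(1R,4R)-4-hydroxy-2,6,6-trimethylcyclohex-2-en-1-yl]-3-methylpenta-2,4-dien-1-yl]triphenylphosphonium chloride | [Cl-].c1ccccc1[P+](c1ccccc1)(c1ccccc1)C/C=C(C)/C=C/[C@H]1C(C)=C[C@H](O)CC1(C)C
F4 | step 4 | 12'-apo-β-caroten-12'-al | CC1=C(/C=C/C(C)=C/C=C/C(C)=C/C=C/C=C(C)/C=O)C(C)(C)CCC1
F5 | step 4 | (1E)-3-methyl-1-[(1R)-2,6,6-trimethylcyclohex-2-en-1-yl]penta-1,4-dien-3-ol, both C3 epimers | C=CC(C)(O)/C=C/[C@H]1C(C)=CCCC1(C)C
F6 | step 4 | [(2E,4E)-3-methyl-5-[(1R)-2,6,6-trimethylcyclohex-2-en-1-yl]penta-2,4-dien-1-yl]triphenylphosphonium bromide | [Br-].c1ccccc1[P+](c1ccccc1)(c1ccccc1)C/C=C(C)/C=C/[C@H]1C(C)=CCCC1(C)C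
F7 | step 6 | (3R,6'R)-3-hydroxy-β,ε-caroten-3'-one | O[C@@H]1CC(C)=C(/C=C/C(C)=C/C=C/C(C)=C/C=C/C=C(C)/C=C/C=C(C)/C=C/[C@H]2C(C)=CC(=O)CC2(C)C)C(C)(C)C1
F8 | step 6 | (3R,6'R)-3'-oxo-β,ε-caroten-3-yl hexadecanoate | CCCCCCCCCCCCCCCC(=O)O[C@@H]1CC(C)=C(/C=C/C(C)=C/C=C/C(C)=C/C=C/C=C(C)/C=C/C=C(C)/C=C/[C@H]2C(C)=CC(=O)CC2(C)C)C(C)(C)C1
F9 | step 6 | (3R,3'S,6'R)-3'-hydroxy-β,ε-caroten-3-yl hexadecanoate | CCCCCCCCCCCCCCCC(=O)O[C@@H]1CC(C)=C(/C=C/C(C)=C/C=C/C(C)=C/C=C/C=C(C)/C=C/C=C(C)/C=C/[C@H]2C(C)=C[C@@H](O)CC2(C)C)C(C)(C)C1
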